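**Conventions.** Terpenoid carbons are labelled C1–C11: C1 is the ether carbon, C2 and C3 the two CH2 groups of the cyclopentane, C4 the quaternary carbon, C5 the ring-fusion CH, C6 and C7 the cyclopropane CH carbons (C6 on C5), C8 the ring CH2, C9 the CH(CH3), C10 the CMe2 carbon and C11 the benzylic carbon. Rings: A arene, B oxepine, C cyclopentane, D cyclohexane, E cyclopropane. "α face" of ring D is the face carrying the C1 oxygen.

## The problem

1. The target joins a diformylphloroglucinol (ring A) to a C14 carane-type terpenoid through two bonds, a tertiary alkyl aryl ether at C1 and a benzylic C–C bond at C11. A seven-membered oxepine (ring B: C11, two aryl carbons, O, C1, C5, C4) therefore bridges C1 and C4 of a cyclopentane (ring C: C1–C5).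
2. Ring C is cis-fused along C1–C5 to a cyclohexane (ring D: C1, C5, C6, C7, C8, C9), which carries a gem-dimethylcyclopropane (ring E: C6, C7, C10) and a methyl group on C9. C4 is quaternary (CH3) and C11 bears the isobutyl group.
3. There are seven stereocentres (C1, C4, C5, C6, C7, C9, C11). The oxygen on C1, the hydrogen on C5, the C9 methyl and ring E all lie on the α face of ring D, and the isobutyl group on C11 points to the side of the one-carbon bridge C5.
4. C1 can control C4 completely, because ring B can span only one face of ring C. The ring fusion can steer reagents at C6/C7, and the bicyclic cage those at C11, only through face selectivity. C1, C5 and C9 have to be created together and in the absolute sense.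
5. The ether at fully substituted C1 cannot be made by substitution late in the synthesis. The cyclopropane and that ether are sensitive to strong acid. The aldehydes and free phenols tolerate neither organolithium nor hydride reagents and must appear last.
6. The enabling feature is at C4: it carries two one-carbon substituents, CH3 and C11, and only the one cis to the C1 oxygen on ring C can reach the aryl carbon ortho to that oxygen. If both are ester groups, closing ring B tells them apart and creates the C4 stereocentre in the same event.

## Retrosynthesis

**Formyl groups.** The two aryl–CHO bonds of 26 are cut first, giving diphenol 25. Carrying aldehydes earlier is excluded by the later organometallic and hydride steps. The forward reaction is a twofold formylation of the only two free positions of ring A, so no regiochemical choice arises.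

**Isobutyl group, phenols and C4 methyl.** The isobutyl group and both phenols of 25 come from the methallyl bis(benzyl ether) 24 in one hydrogenation. The C4 methyl of 24 is traced through mesylate 23 to the hydroxymethyl group of 22, that is, to an ester.

**C11–CH2 bond.** The C11–CH2 bond of 22 is cut to give diol 21 and a methallyl nucleophile. The neighbouring cut, adding the carbon chain to a C11 ketone and removing the oxygen with hydride, would place hydrogen rather than carbon on the open exo face and give the wrong epimer. The forward reaction must ionise a trioxygenated benzylic alcohol under mild Lewis acid and take the nucleophile from the exo face. Diol 21 comes from keto ester 20 by one hydride reduction.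

**Aryl–C11 bond (key cut).** In 20 the bond between ring A and C11 is cut, giving aryllithium 19 and its bromide 18, in which C4 carries two equivalent methyl esters. A Friedel–Crafts closure would need acid, a prior chemical differentiation of the carboxyl groups and a choice among nucleophilic ring positions. Making the O–C1 bond last would mean forming a tertiary ether in a cage. The anionic cut removes ring B and the C4 stereocentre at once, and fixes regiochemistry by the position of bromine. The forward reaction needs bromine–lithium exchange to be faster than attack on the esters.

**Cyclopropane.** The C6–C10 and C7–C10 bonds of 18 are cut to dibromide 17 and then to cyclohexene 16 (a dihalocarbene, then methyl transfer from copper). The more obvious order, closing ring B on the alkene and cyclopropanating afterwards, was set aside for a conformational reason.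
- Once ring B exists, ring D is locked in the half-chair that holds the C9 methyl axial on the α face, while the opposite face carries only the axial C2 methylene. The two faces then differ little.
- In the open hydrindene 16, ring D can flip to the half-chair with the C9 methyl equatorial. There the face syn to ring C is blocked by the pseudoaxial malonate carbon C4 and the α face carries only the axial ether oxygen.

The forward steps need α-face addition and a cuprate that leaves the aryl bromide alone.

**C2 oxygen.** Hydrindene 16 is traced through thionocarbonate 15 and alcohol 14 to ketone 13. The C2 ketone is reintroduced because it activates the dienophile of the next cut. It has to be gone before the aryllithium is made, which would otherwise attack it through a five-membered transition state.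

**C1–C5 and C8–C9 bonds.** Both bonds of 13 are cut in an intramolecular Diels–Alder transform to the achiral triene 12. The tertiary ether is thereby reduced to an enol ether of a phenol, and two rings and three contiguous stereocentres disappear. The forward reaction needs the Z enone (methyl cis to oxygen), the ketone endo (cis fusion) and one enantioface, which only a chiral Lewis acid can supply.

**Triene assembly.**
- The C1=C9 double bond of 12 is cut by an aldol condensation to ketone 8 and acetaldehyde 9, through aldol 10 and mesylate 11.
- The C3–C4 bond of 8 is cut to alkylidene malonate 7 and chloroketone 4 (deconjugative alkylation, which also unmasks the diene).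
- 7 comes from dimethyl malonate 5 and crotonaldehyde 6.
- 4 comes from bromophenol 2 and 1,3-dichloroacetone 3, and 2 from the commercial phenol 1.

## Roads not taken

**Alternative 1:**
- Cut: the C3–C4 bond of ring C, made while C11 and the ring-B oxygen are held together as a lactone.
- Forward step: the enolate at C4 of iodoethyl lactone A2 (a γ-lactone fused to the carane at C1–C5, with a 2-iodoethyl chain on C1) displaces iodide (5-exo-tet) and gives bridged lactone A1, a 2-oxabicyclo[2.2.1]heptan-3-one.
- Merits: the carane part (C6, C7, C9, C10) can come from the chiral pool, so this road needs neither an enantioselective catalyst nor a face-selective carbene addition. In both respects it is better than the chosen plan. C4 is fixed by bridging, as reliably as in the chosen plan.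
- Weak points: after A1 the arene must still be attached twice. Addition of an aryl nucleophile to the lactone carbonyl is feasible. The tertiary C1–O–aryl ether would then have to be forged from a hindered tertiary alkoxide and an electron-rich aryl halide on a congested cage, which leaves the hardest bond of the molecule for the end.
- Comparison: the chosen plan makes that ether in step 2 by alkylating a phenol and lets the cycloaddition make C1 quaternary. Against the chiral-pool advantage it offers a regiochemically fixed C–C closure of ring B, and it accepts steps 7 and 11 as its price.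

**Alternative 2:**
- Cut: the C4–C5 bond and the C1–O bond together.
- Forward step: a Lewis acid turns dienone A4 into a pentadienyl cation that closes conrotatorily (ring C), and the tethered phenol traps the oxyallyl cation at C1 (ring B), giving pentacyclic ketone A3.
- Merits: two rings, the tertiary ether and the quaternary C4 arise in one operation from a carane building block. If it worked it would be clearly shorter than the 19 steps proposed here.
- Weak points:
  - The phenol oxygen can reach the other oxyallyl terminus C3 through a six-membered ring, and C1 only through a seven-membered one, so the regiochemistry of trapping is doubtful.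
  - The sense of conrotation relative to C6/C7/C9 is not secured.
  - The cation bears charge at C5, next to the cyclopropane, which invites ring opening.
  - A3 still carries the C2 ketone and an unfunctionalised C11 methylene, so the isobutyl group must be installed later by benzylic functionalisation beside a quaternary carbon.
- Comparison: the chosen plan is longer, but each ring closure has a single possible regiochemical outcome and no cation is ever generated adjacent to ring E.

**Alternative 3:**
- Cut: C1–C5 and C8–C9.
- Forward step: the chiral-Lewis-acid cycloaddition of triene 12 to cis-hydrindenone A5, which is identical with 13.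
- Merits: the same as for step 7 of the chosen route. The tertiary ether, rings C and D and three stereocentres come from an achiral chain.
- Weak points: as a strategy it rests on its least precedented step and says nothing about ring B or about differentiating the two esters on C4.
- Comparison: up to 13 the two plans coincide and are equally good. The chosen plan puts the strategic weight on the known anionic closure. That closure solves ring B and C4 together and works equally on resolved material, so the cycloaddition can be replaced by a racemic version plus resolution without changing the plan.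

Key step: step 13

Assumption: the carbinol configurations at C2 (14, 15) and C11 (21) are left open, since both centres are removed later and either epimer serves; phenol 1 is bought as such.

## Steps

Step 1
Reactants: 1 3,5-bis(benzyloxy)phenol
Product: 2 2-bromo-3,5-bis(benzyloxy)phenol
Conditions: NBS (1.0 equiv), i-Pr2NH (10 mol %), CH2Cl2, −78 → 0 °C
Reagents that add atoms: N-bromosuccinimide, O=C1CCC(=O)N1Br
Why: Electrophilic aromatic bromination; amine-mediated delivery through the phenol O–H, together with crowding of the position between the two benzyloxy groups, should direct bromine ortho to the hydroxyl group.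

Step 2
Reactants: 2 2-bromo-3,5-bis(benzyloxy)phenol; 3 1,3-dichloroacetone
Product: 4 1-[2-bromo-3,5-bis(benzyloxy)phenoxy]-3-chloropropan-2-one
Conditions: 3 (3 equiv), K2CO3, acetone, rt
Reagents that add atoms: none
Why: Williamson ether synthesis on an α-chloro ketone; the excess of 3 suppresses double substitution, and this trivial SN2 step makes the C–O bond that later becomes the tertiary ether.

Step 3
Reactants: 5 dimethyl malonate; 6 (E)-crotonaldehyde
Product: 7 dimethyl 2-[(2E)-but-2-en-1-ylidene]malonate
Conditions: piperidine (cat.), AcOH (cat.), toluene, reflux, water separator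
Reagents that add atoms: none
Why: Knoevenagel condensation through the iminium ion (1,2-condensation); the malonate is symmetrical, so no geometry arises at the new double bond.

Step 4
Reactants: 7 dimethyl 2-[(2E)-but-2-en-1-ylidene]malonate; 4 1-[2-bromo-3,5-bis(benzyloxy)phenoxy]-3-chloropropan-2-one
Product: 8 dimethyl 2-[(1E)-buta-1,3-dien-1-yl]-2-{3-[2-bromo-3,5-bis(benzyloxy)phenoxy]-2-oxopropyl}malonate
Conditions: NaH (1.05 equiv), THF, 0 °C; then 4, NaI (10 mol %), 0 °C → rt
Reagents that add atoms: none
Why: Deconjugative α-alkylation of an alkylidene malonate: deprotonation of the terminal CH3 gives the extended enolate, which is alkylated at the malonate carbon (C4) by SN2 on the chloromethyl ketone, leaving the (E)-1,3-diene and forming the C3–C4 bond.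

Step 5
Reactants: 8 dimethyl 2-[(1E)-buta-1,3-dien-1-yl]-2-{3-[2-bromo-3,5-bis(benzyloxy)phenoxy]-2-oxopropyl}malonate; 9 acetaldehyde
Product: 10 dimethyl 2-[(1E)-buta-1,3-dien-1-yl]-2-{3-[2-bromo-3,5-bis(benzyloxy)phenoxy]-4-hydroxy-2-oxopentyl}malonate (diastereomer mixture)
Conditions: LiN(i-Pr)2 (1.1 equiv), THF, −78 °C; then 9 (3 equiv), −78 °C; then aq. NH4Cl at −78 °C
Reagents that add atoms: none
Why: Directed aldol addition; kinetic deprotonation should occur at the aryloxy-bearing CH2 (more acidic and unhindered) and not at the neopentyl CH2 next to C4, and the two new sp3 centres are erased in step 6.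

Step 6
Reactants: 10 dimethyl 2-[(1E)-buta-1,3-dien-1-yl]-2-{3-[2-bromo-3,5-bis(benzyloxy)phenoxy]-4-hydroxy-2-oxopentyl}malonate
Product: 12 dimethyl 2-[(1E)-buta-1,3-dien-1-yl]-2-{(3Z)-3-[2-bromo-3,5-bis(benzyloxy)phenoxy]-2-oxopent-3-en-1-yl}malonate, via mesylate 11 (not isolated)
Conditions: MsCl, Et3N, CH2Cl2, −20 °C; then DBU, −20 → 0 °C
Reagents that add atoms: none
Why: Mesylation and E1cB elimination complete the aldol condensation; the Z isomer (methyl anti to the acyl group, cis to the aryloxy group) is the more stable one and should predominate. The triene is kept cold and used at once.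

Step 7
Reactants: 12 dimethyl 2-[(1E)-buta-1,3-dien-1-yl]-2-{(3Z)-3-[2-bromo-3,5-bis(benzyloxy)phenoxy]-2-oxopent-3-en-1-yl}malonate
Product: 13 cis-hydrindenone: rings C and D formed; ketone at C2, two CO2Me on C4, C6=C7 double bond, 2-bromo-3,5-bis(benzyloxy)phenoxy on C1, CH3 on C9; O–C1, H–C5 and CH3–C9 on the same face
Conditions: [Cu(t-Bu-box)](SbF6)2 (10 mol %, ligand antipode chosen to give 13; box = 2,2'-(propane-2,2-diyl)bis(4-tert-butyl-4,5-dihydrooxazole)), 4 Å MS, CH2Cl2, −20 °C → rt
Reagents that add atoms: none
Why: Proposed new method: catalytic enantioselective intramolecular Diels–Alder reaction of a 2-aryloxy enone. The divalent copper centre is expected to bind the ketone and the aryloxy oxygen as a five-membered chelate, activating the C1=C9 dienophile and shielding one of its faces. The tether ketone should sit endo (the usual preference of trienones with the carbonyl in the connecting chain, reinforced because the alternative puts the aryloxy group under the diene), which gives the cis fusion, and the Z geometry places the C9 methyl cis to oxygen. The closest known reactions are the bis(oxazoline)–copper-catalysed intramolecular Diels–Alder reactions of trienoyl imides and the chelation-controlled reactions of 2-alkoxy enones with chiral Lewis acids. The sense of induction cannot be predicted safely, and both ligand antipodes are available.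

Step 8
Reactants: 13 cis-hydrindenone
Product: 14 C2 alcohol of 13 (C2 epimers)
Conditions: NaBH4, MeOH, 0 °C
Reagents that add atoms: none
Why: Hydride reduction of the cyclopentanone, with the hindered esters untouched; methanol keeps any lactonisation onto the cis ester on the open side.

Step 9
Reactants: 14 C2 alcohol
Product: 15 C2 O-phenyl thionocarbonate of 14
Conditions: PhOC(S)Cl, DMAP, MeCN, rt
Reagents that add atoms: O-phenyl chlorothionoformate, S=C(Cl)Oc1ccccc1
Why: Acylation of the secondary alcohol to the radical precursor under non-alkoxide conditions, which avoids attack of an alkoxide on the neighbouring ester.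

Step 10
Reactants: 15 C2 thionocarbonate
Product: 16 hydrindene diester: cis-fused rings C (C1–C5, C2 and C3 both CH2) and D (C6=C7), aryloxy on C1, two CO2Me on C4, CH3 on C9; O–C1, H–C5 and CH3–C9 cis
Conditions: Bu3SnH (1.3 equiv), AIBN (cat.), toluene, 90 °C
Reagents that add atoms: none
Why: Barton–McCombie deoxygenation; the stannyl radical adds to C=S far faster than it abstracts bromine from the electron-rich aryl bromide, and hydrogen transfer to the C2 radical at this stannane concentration should outrun loss of the β-aryloxy group.

Step 11
Reactants: 16 hydrindene diester
Product: 17 10,10-dibromocyclopropane: CBr2 bridging C6 and C7 of 16 on the face of O–C1, H–C5 and CH3–C9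
Conditions: CHBr3, 50 % aq. NaOH, BnEt3NCl (10 mol %), CH2Cl2, 0 °C → rt
Reagents that add atoms: bromoform, BrC(Br)Br
Why: Cis-stereospecific [2+1] addition of dibromocarbene under phase-transfer conditions. In the open hydrindene, ring D can adopt the half-chair with the C9 methyl equatorial, where the face syn to ring C is closed by the pseudoaxial malonate carbon C4 and the α face carries only the axial ether oxygen, so the carbene should add on the α face as the target requires.

Step 12
Reactants: 17 dibromocyclopropane
Product: 18 gem-dimethylcyclopropane (ring E complete): bromoaryl ether with two CO2Me on C4, ring E cis to O–C1, H–C5 and CH3–C9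
Conditions: Me2CuLi (6 equiv, from CuI and MeLi), Et2O, −78 → −20 °C; then MeI (excess), −20 °C → rt
Reagents that add atoms: lithium dimethylcuprate, [Li+].C[Cu-]C; iodomethane, CI
Why: Cuprate gem-dimethylation of a gem-dibromocyclopropane: bromine–copper exchange, 1,2-methyl shift with loss of bromide, then methylation of the cyclopropylcopper by MeI. The strained dibromide should exchange well below the temperature at which a cuprate attacks an electron-rich, doubly ortho-substituted aryl bromide or a hindered ester.

Step 13
Reactants: 18 gem-dimethylcyclopropane bromoaryl ether diester
Product: 20 tetracyclic β-keto ester (ring B closed; aryl ketone at C11; one CO2Me left on C4), via aryllithium 19 (not isolated)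
Conditions: t-BuLi (2.1 equiv), THF (0.01 M), −100 °C; then −78 → −20 °C; then aq. NH4Cl
Reagents that add atoms: none
Why: Parham cyclization: bromine–lithium exchange at −100 °C, assisted by the two flanking oxygens, is faster than addition of t-BuLi to the neopentyl-type esters and gives aryllithium 19, while the second equivalent of t-BuLi destroys the t-BuBr formed. On warming, 19 adds to the ester carbonyl that lies cis to the aryloxy group on ring C (7-exo-trig closure of ring B, forming the aryl–C11 bond), and loss of methoxide gives an aryl ketone that has no enolisable hydrogen and is shielded by two ortho substituents against a second addition. The new stereocentre C4 is controlled entirely by C1: the two esters are diastereotopic, and the one trans to the ether oxygen cannot reach the aryl carbon without an impossible trans-bridged ring, so the group selectivity is geometric and not a matter of rates. The chemoselectivity that is needed (exchange before carbonyl addition, intramolecular before intermolecular acylation) is secured by low temperature, dilution and the hindered position of both esters. The C2 ketone was removed beforehand because it would be attacked through a five-membered transition state. The closest known reaction type is the acylation of an aryllithium, made by halogen–metal exchange, by an ester in the same molecule to give benzo-fused cyclic ketones.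

Step 14
Reactants: 20 tetracyclic β-keto ester
Product: 21 diol: C11 secondary benzylic alcohol (epimers) and CH2OH on C4
Conditions: LiAlH4, THF, 0 °C → rt; aqueous NaOH work-up
Reagents that add atoms: none
Why: Hydride reduction of both the aryl ketone and the ester; the C11 carbinol configuration is immaterial because the centre is ionised in step 15.

Step 15
Reactants: 21 diol
Product: 22 C11-(2-methylallyl) compound with CH2OH on C4; methallyl group on C11 syn to the one-carbon bridge C5
Conditions: methallyltrimethylsilane (3 equiv), BF3·OEt2 (20 mol %), CH2Cl2, −78 → −30 °C
Reagents that add atoms: methallyltrimethylsilane, C=C(C)C[Si](C)(C)C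
Why: Lewis-acid ionisation of the electron-rich benzylic alcohol to a trioxygenated benzyl cation and capture by the allylsilane (Hosomi–Sakurai-type allylation). The nucleophile should enter from the exo face, syn to the one-carbon bridge C5, because the two-carbon bridge C2–C3 lies closer to the endo face, and this gives the C11 configuration of the target. The cation is not adjacent to ring E, and any capture by the neighbouring CH2OH (oxetane) would be reversible.

Step 16
Reactants: 22 C11-methallyl primary alcohol
Product: 23 primary mesylate of 22
Conditions: MsCl, Et3N, CH2Cl2, 0 °C
Reagents that add atoms: methanesulfonyl chloride, CS(=O)(=O)Cl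
Why: Sulfonylation through sulfene is insensitive to the neopentyl environment of the C4 hydroxymethyl group.

Step 17
Reactants: 23 mesylate
Product: 24 C4-methyl compound: C11-methallyl bis(benzyl ether)
Conditions: LiEt3BH (5 equiv), THF, 65 °C
Reagents that add atoms: none
Why: Hydride displacement of a neopentyl sulfonate, for which triethylborohydride is the reagent of choice; it completes the conversion of the spectator ester into the C4 methyl group.

Step 18
Reactants: 24 C11-methallyl bis(benzyl ether)
Product: 25 diphenol with isobutyl group on C11 (both formyl positions of ring A still free)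
Conditions: H2 (1 atm), Pd/C (10 %), EtOAc–MeOH, rt
Reagents that add atoms: none
Why: One hydrogenation saturates the 1,1-disubstituted alkene and hydrogenolyses both benzyl ethers; an unactivated gem-dimethylcyclopropane and the alkyl aryl ether should survive these mild conditions.

Step 19
Reactants: 25 diphenol
Product: 26 CNP0202714.1 (target)
Conditions: Cl2CHOMe (6 equiv), TiCl4 (6 equiv), CH2Cl2, −78 → 0 °C; then ice-water
Reagents that add atoms: dichloromethyl methyl ether, COC(Cl)Cl; water, O
Why: Twofold Rieche formylation, with titanium phenoxide-directed attack at the only two free positions of ring A (each ortho or para to all three oxygens), and hydrolysis of the chloro ethers on work-up to the two aldehydes.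

## Compound list

1 | 3,5-bis(benzyloxy)phenol | Oc1cc(OCc2ccccc2)cc(OCc2ccccc2)c1 | starting material
2 | 2-bromo-3,5-bis(benzyloxy)phenol | Oc1cc(OCc2ccccc2)cc(OCc2ccccc2)c1Br | intermediate
3 | 1,3-dichloroacetone | ClCC(=O)CCl | starting material
4 | 1-[2-bromo-3,5-bis(benzyloxy)phenoxy]-3-chloropropan-2-one | ClCC(=O)COc1cc(OCc2ccccc2)cc(OCc2ccccc2)c1Br | intermediate
5 | dimethyl malonate | COC(=O)CC(=O)OC | starting material
6 | (E)-crotonaldehyde | C/C=C/C=O | starting material
7 | dimethyl 2-[(2E)-but-2-en-1-ylidene]malonate | C/C=C/C=C(C(=O)OC)C(=O)OC | intermediate
8 | dimethyl 2-[(1E)-buta-1,3-dien-1-yl]-2-{3-[2-bromo-3,5-bis(benzyloxy)phenoxy]-2-oxopropyl}malonate | C=C/C=C/C(CC(=O)COc1cc(OCc2ccccc2)cc(OCc2ccccc2)c1Br)(C(=O)OC)C(=O)OC | intermediate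
9 | acetaldehyde | CC=O | starting material
10 | aldol adduct of 8 with acetaldehyde (4-hydroxy-2-oxopentyl chain, diastereomer mixture) | C=C/C=C/C(CC(=O)C(Oc1cc(OCc2ccccc2)cc(OCc2ccccc2)c1Br)C(C)O)(C(=O)OC)C(=O)OC | intermediate
11 | mesylate of 10 (not isolated) | C=C/C=C/C(CC(=O)C(Oc1cc(OCc2ccccc2)cc(OCc2ccccc2)c1Br)C(C)OS(C)(=O)=O)(C(=O)OC)C(=O)OC | intermediate
12 | (Z)-2-aryloxy enone triene | C/C=C(\Oc1cc(OCc2ccccc2)cc(OCc2ccccc2)c1Br)C(=O)CC(/C=C/C=C)(C(=O)OC)C(=O)OC | intermediate
13 | cis-hydrindenone (C2 ketone, C4 gem-diester, C6=C7; O–C1, H–C5, CH3–C9 cis) | Brc1c(OCc2ccccc2)cc(OCc2ccccc2)cc1O[C@]12C(=O)CC(C(=O)OC)(C(=O)OC)[C@H]1C=CC[C@@H]2C | intermediate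
14 | C2 alcohol of 13 (C2 epimers) | Brc1c(OCc2ccccc2)cc(OCc2ccccc2)cc1O[C@]12C(O)CC(C(=O)OC)(C(=O)OC)[C@H]1C=CC[C@@H]2C | intermediate
15 | C2 O-phenyl thionocarbonate of 14 | Brc1c(OCc2ccccc2)cc(OCc2ccccc2)cc1O[C@]12C(OC(=S)Oc3ccccc3)CC(C(=O)OC)(C(=O)OC)[C@H]1C=CC[C@@H]2C | intermediate
16 | hydrindene bromoaryl ether with gem-diester (C6=C7) | Brc1c(OCc2ccccc2)cc(OCc2ccccc2)cc1O[C@]12CCC(C(=O)OC)(C(=O)OC)[C@H]1C=CC[C@@H]2C | intermediate
17 | 10,10-dibromocyclopropane of 16 (α face) | Brc1c(OCc2ccccc2)cc(OCc2ccccc2)cc1O[C@]12CCC(C(=O)OC)(C(=O)OC)[C@H]1[C@H]3[C@@H](C[C@@H]2C)C3(Br)Br | intermediate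
18 | gem-dimethylcyclopropane bromoaryl ether with gem-diester (precursor of the key step) | Brc1c(OCc2ccccc2)cc(OCc2ccccc2)cc1O[C@]12CCC(C(=O)OC)(C(=O)OC)[C@H]1[C@H]3[C@@H](C[C@@H]2C)C3(C)C | intermediate
19 | aryllithium from 18 (not isolated) | [Li]c1c(OCc2ccccc2)cc(OCc2ccccc2)cc1O[C@]12CCC(C(=O)OC)(C(=O)OC)[C@H]1[C@H]3[C@@H](C[C@@H]2C)C3(C)C | intermediate
20 | tetracyclic β-keto ester (ring B closed, ring E present; product of the key step) | O=C1c2c(OCc4ccccc4)cc(OCc4ccccc4)cc2O[C@]23CC[C@@]1(C(=O)OC)[C@H]2[C@H]1[C@@H](C[C@@H]3C)C1(C)C | intermediate
21 | diol (C11–OH epimers, C4–CH2OH) | OC1c2c(OCc4ccccc4)cc(OCc4ccccc4)cc2O[C@]23CC[C@@]1(CO)[C@H]2[C@H]1[C@@H](C[C@@H]3C)C1(C)C | intermediate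
22 | C11-methallyl, C4-hydroxymethyl compound | C=C(C)C[C@H]1c2c(OCc4ccccc4)cc(OCc4ccccc4)cc2O[C@]23CC[C@@]1(CO)[C@H]2[C@H]1[C@@H](C[C@@H]3C)C1(C)C | intermediate
23 | mesylate of 22 | C=C(C)C[C@H]1c2c(OCc4ccccc4)cc(OCc4ccccc4)cc2O[C@]23CC[C@@]1(COS(C)(=O)=O)[C@H]2[C@H]1[C@@H](C[C@@H]3C)C1(C)C | intermediate
24 | C11-methallyl, C4-methyl bis(benzyl ether) | C=C(C)C[C@H]1c2c(OCc4ccccc4)cc(OCc4ccccc4)cc2O[C@]23CC[C@@]1(C)[C@H]2[C@H]1[C@@H](C[C@@H]3C)C1(C)C | intermediate
25 | C11-isobutyl diphenol | CC(C)C[C@H]1c2c(O)cc(O)cc2O[C@]23CC[C@@]1(C)[C@H]2[C@H]1[C@@H](C[C@@H]3C)C1(C)C | intermediate
26 | CNP0202714.1 | CC(C)C[C@H]1c2c(O)c(C=O)c(O)c(C=O)c2O[C@]23CC[C@@]1(C)[C@H]2[C@H]1[C@@H](C[C@@H]3C)C1(C)C | target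

## Step count and least certain steps

Total: 19 steps. Longest linear sequence: 18 steps (from 1 through steps 1, 2 and 4–19; step 3 is a one-step side branch).

**Step 7 (enantioselective cycloaddition).** The catalyst may bind weakly or non-selectively: the aryloxy oxygen is a poor donor and the malonate can compete as a chelating site. That would lead to low enantioselectivity or a racemic background cyclization. Fallback with known chemistry, setting out from 12: the triene is cyclized thermally (toluene, 80–110 °C, BHT), the established behaviour of trienones with the carbonyl in the connecting chain. This gives the racemate, that is 13 together with its mirror image, the enantiomeric cis-hydrindenone F1. The enantiomers are separated by preparative chromatography on a chiral stationary phase, and the route is rejoined at 13.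

**Step 13 (key step).** Ring closure may be slow because the reactive conformer is strained: the aryloxy group and C4 are both equatorial on ring D, and the C9 methyl is axial beneath the inner methyl of ring E. The aryllithium could then be diverted by proton transfer from a benzylic OCH2 group (followed by Wittig rearrangement) or by intermolecular acylation. Fallback, setting out from 16: the ring is closed before the cyclopropane is built.
- The same exchange and closure on the alkene, where that conformer is unstrained, gives the tetracyclic alkene keto ester F2.
- Dibromocarbene addition (CHBr3/NaOH under phase transfer, or neutral PhHgCBr3 if hydroxide threatens the non-enolisable keto ester) gives the dibromocyclopropane keto ester F3.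
- Me2CuLi and then MeI return the route to 20.

This order also takes the aryl bromide out of the cuprate step. Its price is the less predictable face selectivity of the carbene on the locked ring D.

**Step 11 (dibromocarbene addition).** Facial selectivity may be poor, or addition may occur on the face syn to ring C, if the axial aryloxy group hinders the α face more than expected. Fallback, setting out from 16: the carbon is delivered from a hydroxyl group on the correct face.
- Ring B is closed first, giving F2 as above.
- LiAlH4 gives the alkene diol F4, whose C4 hydroxymethyl group lies gauche to C6 on the α side of ring D.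
- A hydroxyl-directed isopropylidene transfer with the zinc carbenoid from Et2Zn and 2,2-diiodopropane (Simmons–Smith type) then gives 21 directly.

**Step 15 (benzylic allylation).** The cation may be attacked from the endo face, or with low selectivity, and the attached group cannot be epimerised afterwards. Fallback, setting out from 20: carbon and hydrogen are attached to C11 in the opposite order.
- i-BuLi/CeCl3 adds to the ketone and gives the tertiary benzylic alcohol F5.
- Ionic hydrogenation (Et3SiH, CF3CO2H) delivers hydride to whichever face of the cation a nucleophile prefers, so the isobutyl group ends on the other face; this gives the isobutyl ester F6.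
- LiAlH4 gives the primary alcohol F7, MsCl the mesylate F8, and LiEt3BH the C4-methyl bis(benzyl ether) F9.
- Hydrogenolysis (H2, Pd/C) returns the route to 25.

Whichever face the cation favours, one of the two orders gives the natural C11 epimer.

**Step 19 (Rieche formylation).** TiCl4 and the HCl set free may open the cyclopropane or ionise the tertiary C1–O bond, or the second formylation may stall. Fallback, setting out from 25 and returning at 26: base-mediated ortho-formylation of the magnesium phenoxides (MgCl2, Et3N, paraformaldehyde, MeCN, reflux). Both free ring positions are ortho to a hydroxyl group, no strong acid is present, and no new intermediate is formed.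

## Further compounds

F1 | step 7 | enantiomer of cis-hydrindenone 13 | Brc1c(OCc2ccccc2)cc(OCc2ccccc2)cc1O[C@@]12C(=O)CC(C(=O)OC)(C(=O)OC)[C@@H]1C=CC[C@H]2C
F2 | step 13 | tetracyclic alkene β-keto ester (ring B closed, C6=C7 still present) | O=C1c2c(OCc4ccccc4)cc(OCc4ccccc4)cc2O[C@]23CC[C@@]1(C(=O)OC)[C@H]2C=CC[C@@H]3C
F3 | step 13 | tetracyclic 10,10-dibromocyclopropane β-keto ester | O=C1c2c(OCc4ccccc4)cc(OCc4ccccc4)cc2O[C@]23CC[C@@]1(C(=O)OC)[C@H]2[C@H]1[C@@H](C[C@@H]3C)C1(Br)Br
F4 | step 11 | tetracyclic alkene diol (C11–OH epimers, C4–CH2OH, C6=C7) | OC1c2c(OCc4ccccc4)cc(OCc4ccccc4)cc2O[C@]23CC[C@@]1(CO)[C@H]2C=CC[C@@H]3C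
F5 | step 15 | C11 tertiary alcohol with isobutyl group, C4 ester (C11 epimers) | CC(C)CC1(O)c2c(OCc4ccccc4)cc(OCc4ccccc4)cc2O[C@]23CC[C@@]1(C(=O)OC)[C@H]2[C@H]1[C@@H](C[C@@H]3C)C1(C)C
F6 | step 15 | C11-isobutyl C4 methyl ester | CC(C)C[C@H]1c2c(OCc4ccccc4)cc(OCc4ccccc4)cc2O[C@]23CC[C@@]1(C(=O)OC)[C@H]2[C@H]1[C@@H](C[C@@H]3C)C1(C)C
F7 | step 15 | C11-isobutyl C4 hydroxymethyl compound | CC(C)C[C@H]1c2c(OCc4ccccc4)cc(OCc4ccccc4)cc2O[C@]23CC[C@@]1(CO)[C@H]2[C@H]1[C@@H](C[C@@H]3C)C1(C)C
F8 | step 15 | mesylate of F7 | CC(C)C[C@H]1c2c(OCc4ccccc4)cc(OCc4ccccc4)cc2O[C@]23CC[C@@]1(COS(C)(=O)=O)[C@H]2[C@H]1[C@@H](C[C@@H]3C)C1(C)C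
F9 | step 15 | C11-isobutyl C4-methyl bis(benzyl ether) | CC(C)C[C@H]1c2c(OCc4ccccc4)cc(OCc4ccccc4)cc2O[C@]23CC[C@@]1(C)[C@H]2[C@H]1[C@@H](C[C@@H]3C)C1(C)C
F0 | step 19 | none | none
A1 | alternative 1 | tetracyclic bridged lactone (2-oxabicyclo[2.2.1]heptan-3-one fused to the carane) | O=C1O[C@]23CC[C@@]1(C)[C@H]2[C@H]1[C@@H](C[C@@H]3C)C1(C)C
A2 | alternative 1 | carane-fused γ-lactone with 2-iodoethyl chain on C1 (C4 epimers) | ICC[C@@]12OC(=O)C(C)[C@H]1[C@H]3[C@@H](C[C@@H]2C)C3(C)C
A3 | alternative 2 | pentacyclic α-aryloxy cyclopentanone with benzylic CH2 | C1c2c(OCc4ccccc4)cc(OCc4ccccc4)cc2O[C@]23C(=O)C[C@@]1(C)[C@H]2[C@H]1[C@@H](C[C@@H]3C)C1(C)C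
A4 | alternative 2 | carenyl alkenyl ketone with tethered phenol (dienone) | O=C(/C=C(\C)Cc1c(O)cc(OCc2ccccc2)cc1OCc1ccccc1)C1=C[C@H]2[C@@H](C[C@@H]1C)C2(C)C
A5 | alternative 3 | cis-hydrindenone aryl ether with gem-diester (identical with 13) | Brc1c(OCc2ccccc2)cc(OCc2ccccc2)cc1O[C@]12C(=O)CC(C(=O)OC)(C(=O)OC)[C@H]1C=CC[C@@H]2C
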